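**Retrosynthetic overview**
1. Target 22 ⇐ its 2-(trimethylsilyl)ethyl (TMSE) ester 21 ⇐ intramolecular Diels–Alder (IMDA) of the linear hexaenoate 20. Both rings close in this one step: the cyclopentene from the C3–C6 tether, the cyclohexene from diene C7=C8–C9=C10 plus dienophile C2=C3.
2. 20 ⇐ late sp2–sp2 Negishi coupling at C8–C9 of two equal-sized halves: trienyl iodide 6 (C9–C14 + Ph) and bromotrienoate 19 (C1–C8).
3. 6 ⇐ phenylacetylene by two rounds of ethynylation and Zr-catalysed carboalumination–iodination.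
4. 19 ⇐ Stille union of the (Z)-vinyl iodide 18 with stannylacrylate 9; 18 ⇐ (R)-Roche ester, which supplies the only pre-formed stereocentre (C6 of the chain, C1 of the target).

Assumption: (E)-3-iodo-2-methylacrylic acid (7) is treated as a purchasable building block. The target configuration read from the SMILES is (1R,3aR,4R,5S,7aS), trans-fused.

**Fragment A: trienyl iodide 6**

Step 1
Reactants: 1 phenylacetylene
Product: 2 (E)-(2-iodovinyl)benzene
Conditions: Cp2Zr(H)Cl, THF, rt; then I2, 0 °C
Reagents that add atoms: iodine, II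
Why: Schwartz hydrozirconation is a syn addition with Zr on the terminal carbon, and iodinolysis proceeds with retention, so only the E iodide forms.

Step 2
Reactants: 2 (E)-(2-iodovinyl)benzene
Product: 3 (E)-but-1-en-3-yn-1-ylbenzene
Conditions: HC≡CMgBr, ZnBr2, THF, 0 °C; then 2, Pd(PPh3)4 (5 mol%), rt
Reagents that add atoms: ethynylmagnesium bromide, C#C[Mg]Br
Why: Negishi alkynylation with ethynylzinc bromide gives the terminal enyne directly with retention of the alkene geometry.

Step 3
Reactants: 3 (E)-but-1-en-3-yn-1-ylbenzene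
Product: 4 [(1E,3E)-4-iodo-3-methylbuta-1,3-dien-1-yl]benzene
Conditions: Me3Al, Cp2ZrCl2, (CH2Cl)2, rt; then I2, THF, −30 → 0 °C
Reagents that add atoms: trimethylaluminium, C[Al](C)C; iodine, II
Why: Negishi Zr-catalysed carboalumination adds Me–Al syn with methyl on the internal carbon, and iodinolysis with retention gives the (E)-trisubstituted iodide.

Step 4
Reactants: 4 [(1E,3E)-4-iodo-3-methylbuta-1,3-dien-1-yl]benzene
Product: 5 [(1E,3E)-3-methylhexa-1,3-dien-5-yn-1-yl]benzene
Conditions: HC≡CMgBr, ZnBr2, THF, 0 °C; then 4, Pd(PPh3)4 (5 mol%), rt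
Reagents that add atoms: ethynylmagnesium bromide, C#C[Mg]Br
Why: A second Negishi alkynylation, stereoretentive at the dienyl iodide.

Step 5
Reactants: 5 [(1E,3E)-3-methylhexa-1,3-dien-5-yn-1-yl]benzene
Product: 6 [(1E,3E,5E)-6-iodo-3,5-dimethylhexa-1,3,5-trien-1-yl]benzene
Conditions: Me3Al, Cp2ZrCl2, (CH2Cl)2, rt; then I2, THF, −30 → 0 °C
Reagents that add atoms: trimethylaluminium, C[Al](C)C; iodine, II
Why: A second syn carboalumination–iodination installs the C10 methyl and the C9 iodide with E geometry; the iodide is isolated and purified before the coupling.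

**C1–C3 unit: stannane 9**

Step 6
Reactants: 7 (E)-3-iodo-2-methylprop-2-enoic acid
Product: 8 2-(trimethylsilyl)ethyl (E)-3-iodo-2-methylprop-2-enoate
Conditions: Me3SiCH2CH2OH, DCC, DMAP (cat.), CH2Cl2, 0 °C → rt
Reagents that add atoms: 2-(trimethylsilyl)ethanol, C[Si](C)(C)CCO
Why: Steglich esterification installs a fluoride-cleavable ester, which can later be removed from a carboxyl on a hindered quaternary carbon without attack at the carbonyl.

Step 7
Reactants: 8 2-(trimethylsilyl)ethyl (E)-3-iodo-2-methylprop-2-enoate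
Product: 9 2-(trimethylsilyl)ethyl (E)-2-methyl-3-(tributylstannyl)prop-2-enoate
Conditions: (Bu3Sn)2, PdCl2(PPh3)2 (5 mol%), THF, 60 °C
Reagents that add atoms: hexabutylditin, CCCC[Sn](CCCC)(CCCC)[Sn](CCCC)(CCCC)CCCC
Why: Pd-catalysed stannylation of the alkenyl iodide with the distannane proceeds with retention of the E geometry.

**Fragment B: bromotrienoate 19**

Step 8
Reactants: 10 methyl (R)-3-hydroxy-2-methylpropanoate
Product: 11 methyl (R)-3-[(tert-butyldimethylsilyl)oxy]-2-methylpropanoate
Conditions: TBSCl, imidazole, CH2Cl2, rt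
Reagents that add atoms: TBSCl, CC(C)(C)[Si](C)(C)Cl
Why: Standard silylation of the primary alcohol; the stereocentre comes from the chiral pool and is untouched.

Step 9
Reactants: 11 methyl (R)-3-[(tert-butyldimethylsilyl)oxy]-2-methylpropanoate
Product: 12 (R)-3-[(tert-butyldimethylsilyl)oxy]-2-methylpropanal
Conditions: DIBAL-H, CH2Cl2, −78 °C; Rochelle salt work-up
Reagents that add atoms: none
Why: Partial ester reduction stops at the tetrahedral aluminate at −78 °C, and the β-silyloxy aldehyde is configurationally stable when kept cold.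

Step 10
Reactants: 12 (R)-3-[(tert-butyldimethylsilyl)oxy]-2-methylpropanal
Product: 13 (S)-tert-butyl[(4,4-dibromo-2-methylbut-3-en-1-yl)oxy]dimethylsilane
Conditions: CBr4, PPh3, 2,6-lutidine, CH2Cl2, 0 °C
Reagents that add atoms: carbon tetrabromide, BrC(Br)(Br)Br
Why: First stage of the Corey–Fuchs reaction (Ramirez dibromo-olefination), non-basic so the α-stereocentre is not epimerised; the descriptor changes only because CIP priorities change.

Step 11
Reactants: 13 (S)-tert-butyl[(4,4-dibromo-2-methylbut-3-en-1-yl)oxy]dimethylsilane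
Product: 14 (S)-tert-butyldimethyl[(2-methylpent-3-yn-1-yl)oxy]silane
Conditions: n-BuLi (2.2 equiv), THF, −78 → 0 °C; then MeI, −78 °C → rt
Reagents that add atoms: iodomethane, CI
Why: Second stage of the Corey–Fuchs reaction (Fritsch–Buttenberg–Wiechell rearrangement to the lithium acetylide), trapped in situ by methylation.

Step 12
Reactants: 14 (S)-tert-butyldimethyl[(2-methylpent-3-yn-1-yl)oxy]silane
Product: 15 (S,E)-[(4-bromo-2-methylpent-3-en-1-yl)oxy](tert-butyl)dimethylsilane
Conditions: Cp2Zr(H)Cl (2 equiv), THF, 50 °C; then NBS, 0 °C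
Reagents that add atoms: N-bromosuccinimide, BrN1C(=O)CCC1=O
Why: Hydrozirconation with excess reagent equilibrates Zr to the methyl-bearing alkyne carbon, away from the branched centre; syn addition and retentive bromination give the (E)-2-bromoalkene, chosen to be orthogonal to the iodide made in Step 15.

Step 13
Reactants: 15 (S,E)-[(4-bromo-2-methylpent-3-en-1-yl)oxy](tert-butyl)dimethylsilane
Product: 16 (S,E)-4-bromo-2-methylpent-3-en-1-ol
Conditions: HF·pyridine, pyridine/THF, 0 °C → rt
Reagents that add atoms: none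
Why: Mild acidic fluoride desilylation leaves the vinyl bromide intact.

Step 14
Reactants: 16 (S,E)-4-bromo-2-methylpent-3-en-1-ol
Product: 17 (S,E)-4-bromo-2-methylpent-3-enal
Conditions: Dess–Martin periodinane, NaHCO3, CH2Cl2, 0 °C; used crude and cold
Reagents that add atoms: none
Why: Buffered Dess–Martin oxidation is neutral and fast, which limits epimerisation or conjugation of the α-chiral β,γ-unsaturated aldehyde.

Step 15
Reactants: 17 (S,E)-4-bromo-2-methylpent-3-enal
Product: 18 (2E,4S,5Z)-2-bromo-6-iodo-4-methylhepta-2,5-diene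
Conditions: EtPPh3I, n-BuLi, THF; I2, −78 °C; NaHMDS, −20 °C; then 17, −78 °C
Reagents that add atoms: (1-iodoethylidene)triphenylphosphorane (generated in situ), CC(I)=P(c1ccccc1)(c1ccccc1)c1ccccc1
Why: The Stork–Zhao-type Wittig olefination is kinetically Z-selective (iodine cis to the chain), which fixes the C4=C5 geometry needed for the cyclopentene; addition at −78 °C outruns enolisation of the aldehyde.

Step 16
Reactants: 18 (2E,4S,5Z)-2-bromo-6-iodo-4-methylhepta-2,5-diene; 9 2-(trimethylsilyl)ethyl (E)-2-methyl-3-(tributylstannyl)prop-2-enoate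
Product: 19 2-(trimethylsilyl)ethyl (2E,4Z,6R,7E)-8-bromo-2,4,6-trimethylnona-2,4,7-trienoate
Conditions: Pd(PPh3)4 (5 mol%), CuTC, [Bu4N][Ph2PO2], DMF, rt
Reagents that add atoms: none
Why: Copper-promoted Stille coupling at rt is selective for C–I over C–Br and stereoretentive at both partners, giving the (2E,4Z)-dienoate under neutral conditions that do not touch the bis-allylic C6–H.

**Fragment union and end-game**

Step 17
Reactants: 6 [(1E,3E,5E)-6-iodo-3,5-dimethylhexa-1,3,5-trien-1-yl]benzene; 19 2-(trimethylsilyl)ethyl (2E,4Z,6R,7E)-8-bromo-2,4,6-trimethylnona-2,4,7-trienoate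
Product: 20 2-(trimethylsilyl)ethyl (2E,4Z,6S,7E,9E,11E,13E)-2,4,6,8,10,12-hexamethyl-14-phenyltetradeca-2,4,7,9,11,13-hexaenoate
Conditions: 6, t-BuLi (2 equiv), Et2O, −78 °C; ZnCl2 (THF), −78 → 0 °C; then 19, Pd(t-Bu3P)2 (5 mol%), THF, rt
Reagents that add atoms: none
Why: Negishi coupling of the trienylzinc (from I/Li exchange and transmetalation) with the alkenyl bromide is stereoretentive and non-basic, so the ester and the acidic C6–H survive; the C6 descriptor changes only through CIP priorities.

Step 18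
Reactants: 20 2-(trimethylsilyl)ethyl (2E,4Z,6S,7E,9E,11E,13E)-2,4,6,8,10,12-hexamethyl-14-phenyltetradeca-2,4,7,9,11,13-hexaenoate
Product: 21 2-(trimethylsilyl)ethyl (1R,3aR,4R,5S,7aS)-1,3,4,5,7-pentamethyl-5-[(1E,3E)-2-methyl-4-phenylbuta-1,3-dien-1-yl]-3a,4,5,7a-tetrahydro-1H-indene-4-carboxylate
Conditions: PhMe (5 mM), BHT (10 mol%), 100 °C, Ar, dark
Reagents that add atoms: none
Why: In the intramolecular Diels–Alder reaction the (E)-enoate puts CO2R cis to H-3a and the (E,E)-diene puts the C4 and C5 methyls cis; the ester-endo transition state gives the trans ring fusion; and A(1,3) strain with the C7 methyl keeps H-1 in the diene plane so the dienophile adds anti to the C1 methyl, setting C3a, C4, C5 and C7a relative to C1.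

Step 19
Reactants: 21 the TMSE ester above
Product: 22 (1R,3aR,4R,5S,7aS)-1,3,4,5,7-pentamethyl-5-[(1E,3E)-2-methyl-4-phenylbuta-1,3-dien-1-yl]-3a,4,5,7a-tetrahydro-1H-indene-4-carboxylic acid (27-nor-zyggomphic acid B)
Conditions: TBAF, THF, rt
Reagents that add atoms: none
Why: Fluoride attacks silicon and fragments the TMSE ester (β-elimination of ethylene), releasing the hindered acid without nucleophilic attack at the carbonyl and without touching any stereocentre.

**Compound list**

1 | phenylacetylene | C#Cc1ccccc1 | starting material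
2 | (E)-(2-iodovinyl)benzene | I/C=C/c1ccccc1 | intermediate
3 | (E)-but-1-en-3-yn-1-ylbenzene | C#C/C=C/c1ccccc1 | intermediate
4 | [(1E,3E)-4-iodo-3-methylbuta-1,3-dien-1-yl]benzene | I/C=C(C)/C=C/c1ccccc1 | intermediate
5 | [(1E,3E)-3-methylhexa-1,3-dien-5-yn-1-yl]benzene | C#C/C=C(C)/C=C/c1ccccc1 | intermediate
6 | [(1E,3E,5E)-6-iodo-3,5-dimethylhexa-1,3,5-trien-1-yl]benzene | I/C=C(C)/C=C(C)/C=C/c1ccccc1 | intermediate
7 | (E)-3-iodo-2-methylprop-2-enoic acid | OC(=O)/C(C)=C/I | starting material
8 | 2-(trimethylsilyl)ethyl (E)-3-iodo-2-methylprop-2-enoate | C[Si](C)(C)CCOC(=O)/C(C)=C/I | intermediate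
9 | 2-(trimethylsilyl)ethyl (E)-2-methyl-3-(tributylstannyl)prop-2-enoate | CCCC[Sn](CCCC)(CCCC)/C=C(C)/C(=O)OCC[Si](C)(C)C | intermediate
10 | methyl (R)-3-hydroxy-2-methylpropanoate | OC[C@@H](C)C(=O)OC | starting material
11 | methyl (R)-3-[(tert-butyldimethylsilyl)oxy]-2-methylpropanoate | CC(C)(C)[Si](C)(C)OC[C@@H](C)C(=O)OC | intermediate
12 | (R)-3-[(tert-butyldimethylsilyl)oxy]-2-methylpropanal | CC(C)(C)[Si](C)(C)OC[C@@H](C)C=O | intermediate
13 | (S)-tert-butyl[(4,4-dibromo-2-methylbut-3-en-1-yl)oxy]dimethylsilane | CC(C)(C)[Si](C)(C)OC[C@@H](C)C=C(Br)Br | intermediate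
14 | (S)-tert-butyldimethyl[(2-methylpent-3-yn-1-yl)oxy]silane | CC(C)(C)[Si](C)(C)OC[C@@H](C)C#CC | intermediate
15 | (S,E)-[(4-bromo-2-methylpent-3-en-1-yl)oxy](tert-butyl)dimethylsilane | CC(C)(C)[Si](C)(C)OC[C@@H](C)/C=C(C)/Br | intermediate
16 | (S,E)-4-bromo-2-methylpent-3-en-1-ol | OC[C@@H](C)/C=C(C)/Br | intermediate
17 | (S,E)-4-bromo-2-methylpent-3-enal | O=C[C@@H](C)/C=C(C)/Br | intermediate
18 | (2E,4S,5Z)-2-bromo-6-iodo-4-methylhepta-2,5-diene | I/C(C)=C\[C@@H](C)/C=C(C)/Br | intermediate
19 | 2-(trimethylsilyl)ethyl (2E,4Z,6R,7E)-8-bromo-2,4,6-trimethylnona-2,4,7-trienoate | C[Si](C)(C)CCOC(=O)/C(C)=C/C(C)=C\[C@@H](C)/C=C(C)/Br | intermediate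
20 | 2-(trimethylsilyl)ethyl (2E,4Z,6S,7E,9E,11E,13E)-2,4,6,8,10,12-hexamethyl-14-phenyltetradeca-2,4,7,9,11,13-hexaenoate | C[Si](C)(C)CCOC(=O)/C(C)=C/C(C)=C\[C@@H](C)/C=C(C)/C=C(C)/C=C(C)/C=C/c1ccccc1 | intermediate
21 | 2-(trimethylsilyl)ethyl (1R,3aR,4R,5S,7aS)-1,3,4,5,7-pentamethyl-5-[(1E,3E)-2-methyl-4-phenylbuta-1,3-dien-1-yl]-3a,4,5,7a-tetrahydro-1H-indene-4-carboxylate | CC1=C[C@](C)(/C=C(C)/C=C/c2ccccc2)[C@](C)(C(=O)OCC[Si](C)(C)C)[C@H]2C(C)=C[C@@H](C)[C@H]12 | intermediate
22 | (1R,3aR,4R,5S,7aS)-1,3,4,5,7-pentamethyl-5-[(1E,3E)-2-methyl-4-phenylbuta-1,3-dien-1-yl]-3a,4,5,7a-tetrahydro-1H-indene-4-carboxylic acid (27-nor-zyggomphic acid B) | CC1=C[C@](C)(/C=C(C)/C=C/c2ccccc2)[C@](C)(C(=O)O)[C@H]2C(C)=C[C@@H](C)[C@H]12 | target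

**Step count**
Total steps: 19 (fragment A 5, stannane 2, fragment B 9, union and end-game 3).
Longest linear sequence: 12 steps (Steps 8–19, from the Roche ester), which is 12/19 ≈ 0.63 of the total.

**Three steps most likely to fail**
1. Step 18 (IMDA). It forms two adjacent quaternary centres through a tether containing a Z-olefin, and may be slow, give the cis-fused (exo) adduct, or lose the C6 stereocentre by a 1,5-H shift. Fallback: build the ester half with a C3 ketone in place of the C4=C5 olefin, giving a doubly activated 4-oxo-2-enoate dienophile that should cyclise at or below rt. Then convert the resulting hydrindanone to the C2=C3 methyl olefin by kinetic enol triflate formation (KHMDS, PhNTf2) and Fe- or Pd-catalysed methylation.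
2. Step 15 (iodo-olefination of aldehyde 17). The α-chiral β,γ-unsaturated aldehyde can epimerise or conjugate under the basic ylide, and yields of this olefination are typically moderate. Fallback: make the (2E,4Z)-dienoate by olefination instead of cross-coupling: Still–Gennari reaction of 17 with a bis(trifluoroethyl) 2-phosphonopropionate (a much less basic, stabilised anion) to the (Z)-enoate, then DIBAL, MnO2 and a Wittig reaction with the TMSE 2-(triphenylphosphoranylidene)propanoate.
3. Step 17 (Negishi union). Risks are incomplete exchange or transmetalation, homocoupling, or sluggish oxidative addition at the hindered trisubstituted bromide. Fallback: reverse the roles of the partners: omit Step 12, carry the C7≡C8 methylalkyne through Steps 13–16, and join it to iodide 6 by regioselective 9-BBN hydroboration of the alkyne followed by Suzuki–Miyaura coupling.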